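Slowness sits in two places in this flask: solid substrate enters solution slowly, and dissolved substrate then meets reagent slowly.

solid substrate 0.020 M; reagent 0.0600 M; time 3.0 min

    solid substrate ⇌ dissolved substrate, rate k1*(cs1 - [dissolved substrate]) while solid is left; crystals form when [dissolved substrate] > cs1 (cs1 = 13 mM, k1 = 0.0066 s⁻¹)
    dissolved substrate + reagent ⇌ target (K2 = 100 M⁻¹, k2 = 0.11 M⁻¹ s⁻¹)
    2 solid substrate → self-condensation product (k3 = 0.11 M⁻¹ s⁻¹)
    solid substrate + target → side product (k4 = 0.21 M⁻¹ s⁻¹)

1. amount of target at 3.0 min, in percent of the solid substrate charged
2. the change that raises the amount of target at 3.0 min, in percent of the solid substrate charged most ("none" if none brings more than 2 percentage points) (zeta / epsilon / eta / none)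
3. amount of target at 3.0 min, in percent of the solid substrate charged, after epsilon

- zeta: doubling the amount of reagent, all else as stated
- epsilon: doubling the dissolution coefficient of step 1, all else as stated
- eta: doubling the solubility in step 1, all else as stated

Let s be the solubility and D the dissolution coefficient. Let C = 0.00660 s⁻¹ be the capture coefficient, the rate constant of target formation times the charged reagent. This is a pseudo-first-order view, taken with reagent at 3.00 equivalents.

Two extreme flasks can be solved in the head. With instant passage, dissolved substrate stands at s, and target reaches Cst, 77.2% of the charge. With instant capture, the solution stays empty, and target reaches Dst, 77.2%. The extremes coincide, since D and C are equal, and that symmetric case is the zero of the scale.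

The real flask has both resistances in line. Setting D(s−A) = CA gives S = DC/(D+C) = 0.00330 s⁻¹, the series constant, with a dissolved level A of half of s, and target forms at Ss. This level is approached with the time τ = 1/(D+C) = 75.8 s, so target is Ss(t − τ(1 − e^(−t/τ))).

S is unchanged if D and C swap, so epsilon and zeta reckon alike, with τ = 50.5 s:

| Change | Target reckoned |
|---|---|
| none | 23.9% |
| epsilon or zeta | 37.4% |
| eta | 47.8% |

I take these as high marks, with eta the best change. Solid must last for them to hold, and at the start self-condensation removes it at 0.0880 mM s⁻¹, about as fast as dissolution at 0.0858 mM s⁻¹.

The forecast gave 20% and 32% after epsilon, and chose eta, since “the stronger driving force gives the highest dissolved level”.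

The simulation gives 19.8%, 31.4% after epsilon, and eta as best, gaining 19 percentage points against 12 points for epsilon and 12 points for zeta.

The series constant puts the dissolved level of this flask at 32.5% of the charge, and the reading is 30.9%. Now take the neighbouring flask charged with 0.012 M of solid substrate. S and τ contain the reagent charge, held here at 0.0600 M, but not the solid substrate charge, so the reckoning keeps 4.77 mM of target, now 39.8% of the charge, and a dissolved level of 54.2%. That flask gives 35.1% of target and 50.4% of dissolved substrate, with solid substrate at 0% at 3.00 min.

(The rate constants come from no measurement; the flask was simulated.)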